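**Plan**
- Retrosynthesis: cut C12–C13 (B-alkyl Suzuki coupling), then C11–C12 and C9–C11 (ylide homologation of a 9α,11-epoxide; methylenation of a C9 ketone), then C5–C10 and C6–C7 together (intramolecular Diels–Alder), then C10–C1 (enolate alkylation), C5=C6 (olefination) and C3–C4 (aldol).
- Enabling feature: the C9 oxygen and the quaternary C10 on the ring-fusion bond C5–C10 correspond to a 2-silyloxydiene C7=C8–C9(OSi)=C10, joined through C1–C4 to a C5=C6 vinyl sulfone. The diene is carried as a 4-silyloxy-2H-thiopyran in which sulfur ties C7 to C20; this locks the s-cis form and the enol ether geometry (tether cis to the silyloxy group).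
- Forward: the C1–C6 chain is built in six steps and alkylated onto the thiopyranone; rings A and B close in one cycloaddition; Raney Ni turns the sulfur bridge into C20H3 and C7H2; the sulfone is removed; the C9 side chain is added last.
- Stereochemistry: C3 from a reagent-controlled Kiyooka aldol; C5 and C10 from the cycloaddition under control of C3 (chair-like tether, equatorial silyloxy group, endo sulfone); C8 by equilibration to the equatorial methyl; C9 by α-face epoxidation of the 9(11)-alkene and opening at C11.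

Key step: step 12

Remark: the target is read as (3S,5S,8R,9R,10S), i.e. 3β-acetoxy-9α-hydroxylabd-13-en-16,15-olide. Labdane locants are used for all bicyclic compounds (ring A = C1–C5, C10; ring B = C5–C10; C17 on C8, C18/C19 on C4, C20 on C10), with α/β as in the usual drawing. N-Ts-D-valine and 3-bromo-2(5H)-furanone are taken as purchasable.

**Route**

Step 1
Reactants: 1 3-(tert-butyldimethylsilyloxy)propanal; 2 1-methoxy-2-methyl-1-(trimethylsilyloxy)prop-1-ene
Product: 3 methyl (3S)-5-(tert-butyldimethylsilyloxy)-3-hydroxy-2,2-dimethylpentanoate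
Conditions: N-Ts-D-valine (1.1 equiv), BH3·THF (1.0 equiv), CH2Cl2, rt then −78 °C; add 1 and 2, −78 °C; pH 7 buffer work-up
Reagents that add atoms: none
Why: Kiyooka aldol (oxazaborolidinone-promoted Mukaiyama aldol); the D-valine-derived promoter should deliver the ketene acetal to the Re face of the aldehyde, which sets C3 as S.

Step 2
Reactants: 3 methyl (3S)-5-(tert-butyldimethylsilyloxy)-3-hydroxy-2,2-dimethylpentanoate
Product: 4 methyl (3S)-3,5-bis(tert-butyldimethylsilyloxy)-2,2-dimethylpentanoate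
Conditions: TBSOTf, 2,6-lutidine, CH2Cl2, 0 °C
Reagents that add atoms: tert-butyldimethylsilyl triflate, CC(C)(C)[Si](C)(C)OS(=O)(=O)C(F)(F)F
Why: Silylation with the silyl triflate and a hindered base is the standard protection of a neopentyl-type secondary alcohol; no stereocentre is touched.

Step 3
Reactants: 4 methyl (3S)-3,5-bis(tert-butyldimethylsilyloxy)-2,2-dimethylpentanoate
Product: 5 (3S)-3,5-bis(tert-butyldimethylsilyloxy)-2,2-dimethylpentanal
Conditions: i-Bu2AlH (1.1 equiv), CH2Cl2, −78 °C; Rochelle salt work-up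
Reagents that add atoms: none
Why: Partial reduction of an ester; the hindered, β-silyloxy-chelated aluminium hemiacetal should persist at −78 °C and release the aldehyde only on work-up.

Step 4
Reactants: 5 (3S)-3,5-bis(tert-butyldimethylsilyloxy)-2,2-dimethylpentanal; 6 diethyl (phenylsulfonyl)methylphosphonate
Product: 7 (1E,4S)-4,6-bis(tert-butyldimethylsilyloxy)-3,3-dimethyl-1-(phenylsulfonyl)hex-1-ene
Conditions: NaH, THF, 0 °C to rt
Reagents that add atoms: none
Why: Horner–Wadsworth–Emmons olefination of a non-enolisable aldehyde with a sulfonyl-stabilised phosphonate, which should give the (E)-vinyl sulfone.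

Step 5
Reactants: 7 (1E,4S)-4,6-bis(tert-butyldimethylsilyloxy)-3,3-dimethyl-1-(phenylsulfonyl)hex-1-ene
Product: 8 (3S,5E)-3-(tert-butyldimethylsilyloxy)-4,4-dimethyl-6-(phenylsulfonyl)hex-5-en-1-ol
Conditions: camphorsulfonic acid (0.1 equiv), MeOH/CH2Cl2 1:1, 0 °C
Reagents that add atoms: none
Why: Acid-catalysed methanolysis (selective desilylation) removes the unhindered primary silyl ether far faster than the secondary one next to the quaternary carbon.

Step 6
Reactants: 8 (3S,5E)-3-(tert-butyldimethylsilyloxy)-4,4-dimethyl-6-(phenylsulfonyl)hex-5-en-1-ol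
Product: 9 (1E,4S)-4-(tert-butyldimethylsilyloxy)-6-iodo-3,3-dimethyl-1-(phenylsulfonyl)hex-1-ene
Conditions: I2, PPh3, imidazole, CH2Cl2, 0 °C to rt
Reagents that add atoms: iodine, II
Why: Appel-type iodination of a primary alcohol by SN2 displacement of the oxyphosphonium group; the vinyl sulfone and the silyl ether are inert to it.

Step 7
Reactants: 10 tetrahydro-4H-thiopyran-4-one
Product: 11 2,3-dihydro-4H-thiopyran-4-one
Conditions: N-chlorosuccinimide, pyridine, CH2Cl2, 0 °C to rt
Reagents that add atoms: none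
Why: Pummerer-type dehydrogenation (S-chlorination, α-chlorosulfide, loss of HCl) gives the vinylogous thioester, a known transformation of this ketone.

Step 8
Reactants: 11 2,3-dihydro-4H-thiopyran-4-one
Product: 12 5-iodo-2,3-dihydro-4H-thiopyran-4-one
Conditions: I2, pyridine, CH2Cl2, rt
Reagents that add atoms: iodine, II
Why: α-Iodination of an enone with I2/pyridine; the sulfur donor at the β-position makes C5 the nucleophilic carbon.

Step 9
Reactants: 12 5-iodo-2,3-dihydro-4H-thiopyran-4-one
Product: 13 5-methyl-2,3-dihydro-4H-thiopyran-4-one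
Conditions: MeB(OH)2, Pd(dppf)Cl2 (5 mol%), K2CO3, dioxane/H2O, 80 °C
Reagents that add atoms: methylboronic acid, CB(O)O
Why: Suzuki–Miyaura methylation of an α-iodoenone, a standard cross-coupling for this substrate class.

Step 10
Reactants: 13 5-methyl-2,3-dihydro-4H-thiopyran-4-one; 9 (1E,4S)-4-(tert-butyldimethylsilyloxy)-6-iodo-3,3-dimethyl-1-(phenylsulfonyl)hex-1-ene
Product: 15 3-[(3S,5E)-3-(tert-butyldimethylsilyloxy)-4,4-dimethyl-6-(phenylsulfonyl)hex-5-en-1-yl]-5-methyl-2,3-dihydro-4H-thiopyran-4-one (both epimers at ring C3), via lithium dienolate 14 (not isolated)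
Conditions: LiN(i-Pr)2, THF, −78 °C; then 9, DMPU, −78 to −30 °C
Reagents that add atoms: none
Why: Stork–Danheiser-type α′-alkylation: the kinetic cross-conjugated enolate of the vinylogous thioester is C-alkylated by the primary iodide, while the quaternary carbon next to the vinyl sulfone shields it from conjugate addition; the new ring stereocentre disappears in step 11.

Step 11
Reactants: 15 3-[(3S,5E)-3-(tert-butyldimethylsilyloxy)-4,4-dimethyl-6-(phenylsulfonyl)hex-5-en-1-yl]-5-methyl-2,3-dihydro-4H-thiopyran-4-one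
Product: 16 4-(tert-butyldimethylsilyloxy)-3-[(3S,5E)-3-(tert-butyldimethylsilyloxy)-4,4-dimethyl-6-(phenylsulfonyl)hex-5-en-1-yl]-5-methyl-2H-thiopyran
Conditions: TBSOTf, Et3N, CH2Cl2, 0 °C
Reagents that add atoms: tert-butyldimethylsilyl triflate, CC(C)(C)[Si](C)(C)OS(=O)(=O)C(F)(F)F
Why: Soft enolisation (silyl triflate/amine) can only remove the C10 hydrogen, and the ring holds C20 cis to C8 and the tether cis to the silyloxy group, so a single diene isomer should form.

Step 12
Reactants: 16 4-(tert-butyldimethylsilyloxy)-3-[(3S,5E)-3-(tert-butyldimethylsilyloxy)-4,4-dimethyl-6-(phenylsulfonyl)hex-5-en-1-yl]-5-methyl-2H-thiopyran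
Product: 17 thia-bridged cycloadduct: 3β,9-bis(tert-butyldimethylsilyloxy)-6α-(phenylsulfonyl)-4,4,8-trimethyl-trans-decal-8-ene with a C7–S–C20H2–C10 bridge on the β-face (5α-H, 7α-H; ring B a boat inside a 2-thiabicyclo[2.2.2]octene)
Conditions: toluene (0.01 M), BHT (cat.), 130 °C, sealed tube
Reagents that add atoms: none
Why: On heating, the ring-locked s-cis diene C7=C8–C9(OTBS)=C10, a thio-analogue of a Danishefsky diene, and the tethered (E)-vinyl sulfone should combine in a concerted, asynchronous [4+2] cycloaddition (type 1 intramolecular Diels–Alder reaction; closest known cases are intramolecular cycloadditions of 4-silyloxy-2H-thiopyrans and of vinyl sulfone trienes), the nucleophilic terminus C10 bonding to the β-carbon C5 and C7 to C6. Ring B closes as the six-membered ring of the cycloaddition and ring A closes as a six-membered carbocycle through the C1–C4 tether, exo with respect to both π-systems. C10 and C7 are fixed by suprafacial addition to one diene face with the sulfide bridge left on the opposite face, and C5 and C6 by the E-geometry (C4 and SO2Ph trans) together with the sulfonyl-endo, tether-exo transition state, which puts C4 syn to the C20 bridge and so gives the trans relation of C5–H and C10–C20. The absolute sense comes from C3 alone: in the chair-like tether the silyloxy group sits equatorial, which selects the diene face leading to 3β-O and 10β-C20. The step therefore needs trans-fusion (endo-sulfonyl) selectivity and diene-face selectivity; the E-dienophile, the ring-locked diene (no inside-methyl penalty, no enol ether isomers) and the equatorial C3 substituent beside the gem-dimethyl group are what should secure them.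

Step 13
Reactants: 17 thia-bridged cycloadduct
Product: 18 3β,9-bis(tert-butyldimethylsilyloxy)-6α-(phenylsulfonyl)-4,4,8,10β-tetramethyl-trans-decal-8-ene (5α-H; C8=C9 silyl enol ether)
Conditions: Raney Ni (W-2, excess), EtOH/THF, rt to 50 °C
Reagents that add atoms: none
Why: Raney nickel desulfurisation (Mozingo-type hydrogenolysis of both C–S bonds) under neutral conditions turns the bridge into the C20 methyl and C7H2; running it before any basic or dissolving-metal step avoids β-elimination between the C6 sulfone and the C7 sulfide.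

Step 14
Reactants: 18 3β,9-bis(tert-butyldimethylsilyloxy)-6α-(phenylsulfonyl)-4,4,8,10β-tetramethyl-trans-decal-8-ene
Product: 19 3β,9-bis(tert-butyldimethylsilyloxy)-4,4,8,10β-tetramethyl-trans-decal-8-ene
Conditions: Na/Hg (6% Na), Na2HPO4, MeOH/THF, −20 to 0 °C
Reagents that add atoms: none
Why: Reductive desulfonylation with sodium amalgam in buffered methanol cleaves the secondary alkyl phenyl sulfone by electron transfer and protonation, while the ketone stays masked as the silyl enol ether.

Step 15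
Reactants: 19 3β,9-bis(tert-butyldimethylsilyloxy)-4,4,8,10β-tetramethyl-trans-decal-8-ene
Product: 21 3β-(tert-butyldimethylsilyloxy)-4,4,8α,10β-tetramethyl-trans-decalin-9-one, via 8β-methyl ketone 20 (not isolated)
Conditions: n-Bu4NF (1.1 equiv), THF, 0 °C; then NaOMe (cat.), MeOH, rt
Reagents that add atoms: none
Why: Fluoride cleaves the enol silyl ether much faster than the hindered C3 ether, and methoxide equilibration should then move the C8 methyl to the equatorial α-position, away from the syn-axial C20 methyl (thermodynamic control of C8).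

Step 16
Reactants: 21 3β-(tert-butyldimethylsilyloxy)-4,4,8α,10β-tetramethyl-trans-decalin-9-one
Product: 22 3β-(tert-butyldimethylsilyloxy)-9-methylene-4,4,8α,10β-tetramethyl-trans-decalin (C9=C11H2)
Conditions: Ph3PCH3Br, KOtBu, toluene, 100 °C
Reagents that add atoms: methyltriphenylphosphonium bromide, C[P+](c1ccccc1)(c1ccccc1)c1ccccc1.[Br-]
Why: Wittig methylenation with the ylide at elevated temperature is the established answer to hindered ketones; C8 is already the thermodynamic epimer, so the basic medium cannot erode it.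

Step 17
Reactants: 22 3β-(tert-butyldimethylsilyloxy)-9-methylene-4,4,8α,10β-tetramethyl-trans-decalin
Product: 23 9α,11-epoxide of 22 (spiro-oxirane at C9; oxygen α, C11 β)
Conditions: mCPBA, NaHCO3, CH2Cl2, 0 °C
Reagents that add atoms: 3-chloroperbenzoic acid, OOC(=O)c1cccc(Cl)c1
Why: Prilezhaev epoxidation; the peracid should approach the exocyclic alkene from the α-face, anti to the axial C20 methyl on the neighbouring carbon, which places the oxygen 9α.

Step 18
Reactants: 23 9α,11-epoxide of 22
Product: 24 3β-(tert-butyldimethylsilyloxy)-9β-vinyl-4,4,8α,10β-tetramethyl-trans-decalin-9α-ol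
Conditions: Me3S+ I− (4 equiv), n-BuLi (3.8 equiv), THF, −10 °C to rt
Reagents that add atoms: trimethylsulfonium iodide, C[S+](C)C.[I-]
Why: Epoxide-to-allylic-alcohol homologation with excess dimethylsulfonium methylide: the ylide opens the epoxide at the CH2 terminus C11 and the sulfonium salt formed undergoes ylide-mediated elimination, so C9 keeps its configuration.

Step 19
Reactants: 24 3β-(tert-butyldimethylsilyloxy)-9β-vinyl-4,4,8α,10β-tetramethyl-trans-decalin-9α-ol
Product: 25 9β-vinyl-4,4,8α,10β-tetramethyl-trans-decalin-3β,9α-diol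
Conditions: n-Bu4NF (3 equiv), THF, 60 °C
Reagents that add atoms: none
Why: Fluoride desilylation at elevated temperature removes the hindered 3β-silyl ether before any base- or fluoride-sensitive group is present.

Step 20
Reactants: 25 9β-vinyl-4,4,8α,10β-tetramethyl-trans-decalin-3β,9α-diol
Product: 26 3β-acetoxy-9β-vinyl-4,4,8α,10β-tetramethyl-trans-decalin-9α-ol
Conditions: Ac2O, pyridine, DMAP (cat.), CH2Cl2, rt
Reagents that add atoms: acetic anhydride, CC(=O)OC(C)=O
Why: Acetylation takes only the secondary equatorial alcohol; the tertiary, axial C9 alcohol flanked by two substituted carbons is inert under these conditions.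

Step 21
Reactants: 26 3β-acetoxy-9β-vinyl-4,4,8α,10β-tetramethyl-trans-decalin-9α-ol; 27 3-bromo-2(5H)-furanone
Product: 29 3β-acetoxy-9α-hydroxylabd-13-en-16,15-olide, (3S,5S,8R,9R,10S), via B-alkyl-9-BBN adduct 28 (not isolated)
Conditions: 9-BBN, THF, rt to 40 °C; then 27, Pd(dppf)Cl2 (5 mol%), AsPh3, Cs2CO3, DMF/H2O, rt
Reagents that add atoms: none
Why: Anti-Markovnikov hydroboration of the monosubstituted alkene with 9-BBN, then B-alkyl Suzuki–Miyaura coupling with the α-bromobutenolide, forms C12–C13 under mild aqueous base that the hindered acetate and the butenolide should tolerate.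

**Compound list**

1 | 3-(tert-butyldimethylsilyloxy)propanal | O=CCCO[Si](C)(C)C(C)(C)C | starting material
2 | 1-methoxy-2-methyl-1-(trimethylsilyloxy)prop-1-ene | COC(O[Si](C)(C)C)=C(C)C | starting material
3 | methyl (3S)-5-(tert-butyldimethylsilyloxy)-3-hydroxy-2,2-dimethylpentanoate | COC(=O)C(C)(C)[C@@H](O)CCO[Si](C)(C)C(C)(C)C | intermediate
4 | methyl (3S)-3,5-bis(tert-butyldimethylsilyloxy)-2,2-dimethylpentanoate | COC(=O)C(C)(C)[C@@H](O[Si](C)(C)C(C)(C)C)CCO[Si](C)(C)C(C)(C)C | intermediate
5 | (3S)-3,5-bis(tert-butyldimethylsilyloxy)-2,2-dimethylpentanal | O=CC(C)(C)[C@@H](O[Si](C)(C)C(C)(C)C)CCO[Si](C)(C)C(C)(C)C | intermediate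
6 | diethyl (phenylsulfonyl)methylphosphonate | CCOP(=O)(CS(=O)(=O)c1ccccc1)OCC | starting material
7 | (1E,4S)-4,6-bis(tert-butyldimethylsilyloxy)-3,3-dimethyl-1-(phenylsulfonyl)hex-1-ene | O=S(=O)(/C=C/C(C)(C)[C@@H](O[Si](C)(C)C(C)(C)C)CCO[Si](C)(C)C(C)(C)C)c1ccccc1 | intermediate
8 | (3S,5E)-3-(tert-butyldimethylsilyloxy)-4,4-dimethyl-6-(phenylsulfonyl)hex-5-en-1-ol | OCC[C@H](O[Si](C)(C)C(C)(C)C)C(C)(C)/C=C/S(=O)(=O)c1ccccc1 | intermediate
9 | (1E,4S)-4-(tert-butyldimethylsilyloxy)-6-iodo-3,3-dimethyl-1-(phenylsulfonyl)hex-1-ene | ICC[C@H](O[Si](C)(C)C(C)(C)C)C(C)(C)/C=C/S(=O)(=O)c1ccccc1 | intermediate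
10 | tetrahydro-4H-thiopyran-4-one | O=C1CCSCC1 | starting material
11 | 2,3-dihydro-4H-thiopyran-4-one | O=C1CCSC=C1 | intermediate
12 | 5-iodo-2,3-dihydro-4H-thiopyran-4-one | O=C1CCSC=C1I | intermediate
13 | 5-methyl-2,3-dihydro-4H-thiopyran-4-one | CC1=CSCCC1=O | intermediate
14 | lithium 5-methyl-2H-thiopyran-4-olate (kinetic enolate of 13) | [Li]OC1=CCSC=C1C | intermediate
15 | 3-[(3S,5E)-3-(tert-butyldimethylsilyloxy)-4,4-dimethyl-6-(phenylsulfonyl)hex-5-en-1-yl]-5-methyl-2,3-dihydro-4H-thiopyran-4-one (both epimers at ring C3) | CC1=CSCC(CC[C@H](O[Si](C)(C)C(C)(C)C)C(C)(C)/C=C/S(=O)(=O)c2ccccc2)C1=O | intermediate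
16 | 4-(tert-butyldimethylsilyloxy)-3-[(3S,5E)-3-(tert-butyldimethylsilyloxy)-4,4-dimethyl-6-(phenylsulfonyl)hex-5-en-1-yl]-5-methyl-2H-thiopyran | CC1=CSCC(CC[C@H](O[Si](C)(C)C(C)(C)C)C(C)(C)/C=C/S(=O)(=O)c2ccccc2)=C1O[Si](C)(C)C(C)(C)C | intermediate
17 | thia-bridged cycloadduct: 3β,9-bis(tert-butyldimethylsilyloxy)-6α-(phenylsulfonyl)-4,4,8-trimethyl-trans-decal-8-ene with β-face C7–S–C20H2–C10 bridge (5α-H, 7α-H) | CC(C)(C)[Si](C)(C)O[C@H]1CC[C@@]2(CS3)[C@@H]([C@@H](S(=O)(=O)c4ccccc4)[C@H]3C(C)=C2O[Si](C)(C)C(C)(C)C)C1(C)C | intermediate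
18 | 3β,9-bis(tert-butyldimethylsilyloxy)-6α-(phenylsulfonyl)-4,4,8,10β-tetramethyl-trans-decal-8-ene | CC(C)(C)[Si](C)(C)O[C@H]1CC[C@@]2(C)[C@@H]([C@@H](S(=O)(=O)c3ccccc3)CC(C)=C2O[Si](C)(C)C(C)(C)C)C1(C)C | intermediate
19 | 3β,9-bis(tert-butyldimethylsilyloxy)-4,4,8,10β-tetramethyl-trans-decal-8-ene | CC(C)(C)[Si](C)(C)O[C@H]1CC[C@@]2(C)[C@@H](CCC(C)=C2O[Si](C)(C)C(C)(C)C)C1(C)C | intermediate
20 | 3β-(tert-butyldimethylsilyloxy)-4,4,8β,10β-tetramethyl-trans-decalin-9-one (8-epimer of 21) | CC(C)(C)[Si](C)(C)O[C@H]1CC[C@@]2(C)[C@@H](CC[C@H](C)C2=O)C1(C)C | intermediate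
21 | 3β-(tert-butyldimethylsilyloxy)-4,4,8α,10β-tetramethyl-trans-decalin-9-one | CC(C)(C)[Si](C)(C)O[C@H]1CC[C@@]2(C)[C@@H](CC[C@@H](C)C2=O)C1(C)C | intermediate
22 | 3β-(tert-butyldimethylsilyloxy)-9-methylene-4,4,8α,10β-tetramethyl-trans-decalin | CC(C)(C)[Si](C)(C)O[C@H]1CC[C@@]2(C)[C@@H](CC[C@@H](C)C2=C)C1(C)C | intermediate
23 | 9α,11-epoxide of 22 (spiro-oxirane, oxygen α) | CC(C)(C)[Si](C)(C)O[C@H]1CC[C@@]2(C)[C@@H](CC[C@@H](C)[C@]2(O3)C3)C1(C)C | intermediate
24 | 3β-(tert-butyldimethylsilyloxy)-9β-vinyl-4,4,8α,10β-tetramethyl-trans-decalin-9α-ol | CC(C)(C)[Si](C)(C)O[C@H]1CC[C@@]2(C)[C@@H](CC[C@@H](C)[C@]2(O)C=C)C1(C)C | intermediate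
25 | 9β-vinyl-4,4,8α,10β-tetramethyl-trans-decalin-3β,9α-diol | O[C@H]1CC[C@@]2(C)[C@@H](CC[C@@H](C)[C@]2(O)C=C)C1(C)C | intermediate
26 | 3β-acetoxy-9β-vinyl-4,4,8α,10β-tetramethyl-trans-decalin-9α-ol | CC(=O)O[C@H]1CC[C@@]2(C)[C@@H](CC[C@@H](C)[C@]2(O)C=C)C1(C)C | intermediate
27 | 3-bromo-2(5H)-furanone | O=C1OCC=C1Br | starting material
28 | 9-[2-(3β-acetoxy-9α-hydroxy-4,4,8α,10β-tetramethyl-trans-decalin-9β-yl)ethyl]-9-borabicyclo[3.3.1]nonane | CC(=O)O[C@H]1CC[C@@]2(C)[C@@H](CC[C@@H](C)[C@]2(O)CCB3C4CCCC3CCC4)C1(C)C | intermediate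
29 | 3β-acetoxy-9α-hydroxylabd-13-en-16,15-olide, (3S,5S,8R,9R,10S) | CC(=O)O[C@H]1CC[C@@]2(C)[C@@H](CC[C@@H](C)[C@]2(O)CCC2=CCOC2=O)C1(C)C | target

**Step count and risks**

Total steps: 21. Longest linear sequence: 18 steps (steps 1–6 and 10–21, from 1); steps 7–9 form the short thiopyranone branch.

Steps most likely to fail:

1. Step 12. The cycloaddition may not discriminate well enough between the sulfonyl-endo (trans-fusion) and sulfonyl-exo transition states or between the two diene faces, and the 2H-thiopyran may undergo thermal hydrogen shift or oligomerisation before it cyclises. Fallback: the same two bonds are made stepwise from ketone 15 by an intramolecular double Michael addition. With LiN(SiMe3)2 in THF at −78 °C the C10 enolate should add 6-exo to C5 of the vinyl sulfone, and the α-sulfonyl carbanion then closes onto C7 of the vinylogous thioester. A cold quench gives the thia-bridged 9-ketone F1. Soft enolisation of this ketone (TBSOTf, Et3N), which can only go towards C8, rejoins the route at 17.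

2. Step 21. Transmetalation of the hindered alkylborane may be slower than base-induced decay of the bromobutenolide or protodeboronation. Fallback from 26: hydroboration with 9-BBN and oxidation with NaBO3 gives the primary alcohol F2. PPh3/I2/imidazole converts it into the iodide F3. Alkylation of the lithium enolate of 3-(phenylthio)dihydrofuran-2(3H)-one (excess; LiN(i-Pr)2, THF/DMPU) gives the α-phenylthio lactone F4. Oxidation with mCPBA at −78 °C gives the sulfoxide F5, and thermal syn-elimination into the ring (toluene, 110 °C) gives the butenolide 29.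

3. Step 18. Attack of the ylide at C11 may be too slow beside the fully substituted C9, so that lithium-salt-promoted rearrangement of the epoxide competes. Fallback from 22: dihydroxylation from the α-face (OsO4 cat., N-methylmorpholine N-oxide) gives the 9α,11-diol F6. Parikh–Doering oxidation (SO3·pyridine, DMSO, Et3N) gives the α-hydroxy aldehyde F7, and Wittig methylenation (Ph3P=CH2, excess) returns to 24.

Further compounds

F1 | step 12 | thia-bridged ketone: 3β-(tert-butyldimethylsilyloxy)-6α-(phenylsulfonyl)-4,4,8-trimethyl-trans-decalin-9-one with β-face C7–S–C20H2–C10 bridge (C8 epimers) | CC(C)(C)[Si](C)(C)O[C@H]1CC[C@@]2(CS3)[C@@H]([C@@H](S(=O)(=O)c4ccccc4)[C@H]3C(C)C2=O)C1(C)C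
F2 | step 21 | 3β-acetoxy-9β-(2-hydroxyethyl)-4,4,8α,10β-tetramethyl-trans-decalin-9α-ol | CC(=O)O[C@H]1CC[C@@]2(C)[C@@H](CC[C@@H](C)[C@]2(O)CCO)C1(C)C
F3 | step 21 | 3β-acetoxy-9β-(2-iodoethyl)-4,4,8α,10β-tetramethyl-trans-decalin-9α-ol | CC(=O)O[C@H]1CC[C@@]2(C)[C@@H](CC[C@@H](C)[C@]2(O)CCI)C1(C)C
F4 | step 21 | 3-[2-(3β-acetoxy-9α-hydroxy-4,4,8α,10β-tetramethyl-trans-decalin-9β-yl)ethyl]-3-(phenylthio)dihydrofuran-2(3H)-one (epimers at the lactone α-carbon) | CC(=O)O[C@H]1CC[C@@]2(C)[C@@H](CC[C@@H](C)[C@]2(O)CCC2(Sc3ccccc3)CCOC2=O)C1(C)C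
F5 | step 21 | sulfoxide of F4 | CC(=O)O[C@H]1CC[C@@]2(C)[C@@H](CC[C@@H](C)[C@]2(O)CCC2(S(=O)c3ccccc3)CCOC2=O)C1(C)C
F6 | step 18 | 3β-(tert-butyldimethylsilyloxy)-9β-(hydroxymethyl)-4,4,8α,10β-tetramethyl-trans-decalin-9α-ol | CC(C)(C)[Si](C)(C)O[C@H]1CC[C@@]2(C)[C@@H](CC[C@@H](C)[C@]2(O)CO)C1(C)C
F7 | step 18 | 3β-(tert-butyldimethylsilyloxy)-9α-hydroxy-4,4,8α,10β-tetramethyl-trans-decalin-9β-carbaldehyde | CC(C)(C)[Si](C)(C)O[C@H]1CC[C@@]2(C)[C@@H](CC[C@@H](C)[C@]2(O)C=O)C1(C)C
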